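**Retrosynthetic overview**
1. Target 38 ⇐ (R)-CBS reduction of the C9 enone 37 ⇐ intramolecular Nozaki–Hiyama–Kishi closure of the ten-membered ring (C9–C10) from iodo-aldehyde 35, which already carries the (R)-2-methylbutanoate.
2. 35 ⇐ γ-lactone 32 (Felkin reduction of the C6 ketone, then lactonisation) ⇐ enone 30 ⇐ C5–C6 union of West alkyne 15 (Negishi carboalumination sets 4E and C15) with East aldehyde 27.
3. West 15 (C1–C5, C10, C14) ⇐ Evans–Crimmins glycolate alkylation (sets C3) with Z-iodo-bromide 4 from but-2-yn-1-ol.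
4. East 27 (C6–C9, C11–C13) ⇐ Evans enolate of a pentenoyl imide + methyl (R)-lactate triflate (C7 by auxiliary, C11 by SN2 inversion).
5. Ring order: γ-lactone first, ten-membered carbocycle last.

Assumption: germacranolide numbering (C1–C15; carbinols C3, C6, C9; lactone C12) is used for positions; the target is taken exactly as drawn (3S,6S,7S,9S,11R; 1(10)Z,4E; (R)-2-methylbutanoate).

**West fragment**

Step 1
Reactants: 1 but-2-yn-1-ol
Product: 3 (2Z)-3-iodobut-2-en-1-ol, via cyclic Z-alkenylalanate 2 (not isolated)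
Conditions: Red-Al, THF, 0 °C to rt; then I2, −78 to 0 °C
Reagents that add atoms: iodine, II; Red-Al, [Na+].COCCO[AlH2-]OCCOC (its Na, Al and alkoxy atoms stay only in 2)
Why: Hydroxyl-directed trans-hydroalumination places Al on C3 cis to CH2O in a five-membered alanate, and iodinolysis with retention gives the Z-iodide that becomes the C1=C10 geometry.

Step 2
Reactants: 3 (2Z)-3-iodobut-2-en-1-ol
Product: 4 (2Z)-1-bromo-3-iodobut-2-ene
Conditions: CBr4, PPh3, CH2Cl2, 0 °C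
Reagents that add atoms: carbon tetrabromide, BrC(Br)(Br)Br
Why: Appel bromination of the primary allylic alcohol proceeds by SN2 without touching the vinyl iodide or its geometry.

Step 3
Reactants: 5 glycolic acid
Product: 7 [(tert-butyldimethylsilyl)oxy]acetic acid, via bis-silylated glycolate 6 (not isolated)
Conditions: TBSCl (2.2 equiv), imidazole, DMF, rt; then K2CO3 (cat.), MeOH–H2O, rt
Reagents that add atoms: tert-butyldimethylsilyl chloride, CC(C)(C)[Si](C)(C)Cl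
Why: Exhaustive silylation followed by selective solvolysis of the much more labile silyl ester leaves the TBS ether.

Step 4
Reactants: 7 [(tert-butyldimethylsilyl)oxy]acetic acid; 8 (4R)-4-benzyl-1,3-oxazolidin-2-one
Product: 10 (4R)-4-benzyl-3-{[(tert-butyldimethylsilyl)oxy]acetyl}-1,3-oxazolidin-2-one, via mixed pivalic anhydride 9 (not isolated)
Conditions: PivCl, Et3N, THF, −20 °C; then 8, LiCl, −20 °C to rt
Reagents that add atoms: pivaloyl chloride, CC(C)(C)C(=O)Cl (its atoms stay only in 9)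
Why: Mixed-anhydride N-acylation; the oxazolidinone attacks the less hindered glycolyl carbonyl of the anhydride.

Step 5
Reactants: 10 (4R)-4-benzyl-3-{[(tert-butyldimethylsilyl)oxy]acetyl}-1,3-oxazolidin-2-one; 4 (2Z)-1-bromo-3-iodobut-2-ene
Product: 12 (4R)-4-benzyl-3-[(2S,4Z)-2-[(tert-butyldimethylsilyl)oxy]-5-iodohex-4-enoyl]-1,3-oxazolidin-2-one, via sodium Z-enolate 11 (not isolated)
Conditions: NaHMDS, THF, −78 °C; then 4, −78 to −45 °C
Reagents that add atoms: sodium bis(trimethylsilyl)amide, [Na+].C[Si](C)(C)[N-][Si](C)(C)C (Na stays only in 11)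
Why: Evans–Crimmins glycolate alkylation; the chelated Z-enolate is alkylated (SN2) on the face opposite the benzyl group, which sets C3 as S.

Step 6
Reactants: 12 (4R)-4-benzyl-3-[(2S,4Z)-2-[(tert-butyldimethylsilyl)oxy]-5-iodohex-4-enoyl]-1,3-oxazolidin-2-one
Product: 13 (2S,4Z)-2-[(tert-butyldimethylsilyl)oxy]-5-iodohex-4-en-1-ol
Conditions: LiBH4, THF, 0 °C
Reagents that add atoms: none
Why: Reductive cleavage of the exocyclic imide carbonyl releases the auxiliary without affecting the vinyl iodide or C3.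

Step 7
Reactants: 13 (2S,4Z)-2-[(tert-butyldimethylsilyl)oxy]-5-iodohex-4-en-1-ol
Product: 14 (2S,4Z)-2-[(tert-butyldimethylsilyl)oxy]-5-iodohex-4-enal
Conditions: Dess–Martin periodinane, CH2Cl2, 0 °C to rt
Reagents that add atoms: none
Why: Dess–Martin oxidation gives the α-silyloxy aldehyde under non-basic conditions, so C3 is not epimerised.

Step 8
Reactants: 14 (2S,4Z)-2-[(tert-butyldimethylsilyl)oxy]-5-iodohex-4-enal
Product: 15 tert-butyl{[(3S,5Z)-6-iodohept-5-en-1-yn-3-yl]oxy}dimethylsilane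
Conditions: dimethyl (1-diazo-2-oxopropyl)phosphonate, K2CO3, MeOH, 0 °C to rt
Reagents that add atoms: dimethyl (1-diazo-2-oxopropyl)phosphonate (Ohira–Bestmann reagent), CC(=O)C(=[N+]=[N-])P(=O)(OC)OC
Why: Seyferth–Gilbert homologation (Ohira–Bestmann) adds C5 as the alkyne terminus under conditions mild enough for the α-silyloxy centre and the vinyl iodide.

**East fragment**

Step 9
Reactants: 8 (4R)-4-benzyl-1,3-oxazolidin-2-one; 16 pent-4-enoyl chloride
Product: 18 (4R)-4-benzyl-3-(pent-4-enoyl)-1,3-oxazolidin-2-one, via lithium oxazolidinide 17 (not isolated)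
Conditions: n-BuLi, THF, −78 °C; then 16, −78 to 0 °C
Reagents that add atoms: n-butyllithium, [Li]CCCC (Li stays only in 17)
Why: Standard N-acylation of the lithiated auxiliary.

Step 10
Reactants: 19 methyl (2R)-2-hydroxypropanoate (methyl D-lactate)
Product: 20 methyl (2R)-2-{[(trifluoromethyl)sulfonyl]oxy}propanoate
Conditions: Tf2O, 2,6-lutidine, CH2Cl2, −78 to 0 °C
Reagents that add atoms: trifluoromethanesulfonic anhydride, O=S(=O)(OS(=O)(=O)C(F)(F)F)C(F)(F)F
Why: O-Sulfonylation does not touch the stereocentre, so the R configuration is retained.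

Step 11
Reactants: 18 (4R)-4-benzyl-3-(pent-4-enoyl)-1,3-oxazolidin-2-one; 20 methyl (2R)-2-{[(trifluoromethyl)sulfonyl]oxy}propanoate
Product: 22 methyl (2R,3S)-3-{[(4R)-4-benzyl-2-oxo-1,3-oxazolidin-3-yl]carbonyl}-2-methylhex-5-enoate, via lithium Z-enolate 21 (not isolated)
Conditions: LDA, THF, −78 °C; then 20, −78 to −40 °C
Reagents that add atoms: lithium diisopropylamide, [Li+].CC(C)[N-]C(C)C (Li stays only in 21)
Why: Evans alkylation with an α-triflyloxy ester; the auxiliary face sets C7 (S) and clean SN2 inversion of the R-triflate sets C11 (R), giving the 2,3-disubstituted succinate.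

Step 12
Reactants: 22 methyl (2R,3S)-3-{[(4R)-4-benzyl-2-oxo-1,3-oxazolidin-3-yl]carbonyl}-2-methylhex-5-enoate
Product: 24 methyl (2R,3S)-3-{[(4R)-4-benzyl-2-oxo-1,3-oxazolidin-3-yl]carbonyl}-2-methyl-5-oxopentanoate, via secondary ozonide 23 (not isolated)
Conditions: O3, CH2Cl2, −78 °C; then Me2S, −78 °C to rt
Reagents that add atoms: ozone, [O-][O+]=O
Why: Ozonolysis of the only alkene unveils C9 at the aldehyde level before any other olefin is present.

Step 13
Reactants: 24 methyl (2R,3S)-3-{[(4R)-4-benzyl-2-oxo-1,3-oxazolidin-3-yl]carbonyl}-2-methyl-5-oxopentanoate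
Product: 25 methyl (2R,3S)-3-{[(4R)-4-benzyl-2-oxo-1,3-oxazolidin-3-yl]carbonyl}-5,5-dimethoxy-2-methylpentanoate
Conditions: HC(OMe)3, PPTS (cat.), MeOH, rt
Reagents that add atoms: trimethyl orthoformate, COC(OC)OC
Why: Acid-catalysed acetalisation masks C9 until just before the macrocyclisation.

Step 14
Reactants: 25 methyl (2R,3S)-3-{[(4R)-4-benzyl-2-oxo-1,3-oxazolidin-3-yl]carbonyl}-5,5-dimethoxy-2-methylpentanoate
Product: 26 methyl (2R,3S)-3-[(ethylsulfanyl)carbonyl]-5,5-dimethoxy-2-methylpentanoate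
Conditions: EtSH, n-BuLi, THF, 0 °C
Reagents that add atoms: ethanethiol, CCS
Why: Lithium thiolate cleaves the activated exocyclic imide carbonyl selectively over the methyl ester and does not epimerise C7.

Step 15
Reactants: 26 methyl (2R,3S)-3-[(ethylsulfanyl)carbonyl]-5,5-dimethoxy-2-methylpentanoate
Product: 27 methyl (2R,3S)-3-formyl-5,5-dimethoxy-2-methylpentanoate
Conditions: Et3SiH, 10% Pd/C (cat.), acetone, rt
Reagents that add atoms: none
Why: Fukuyama reduction converts the thioester to the C6 aldehyde under neutral conditions that leave the ester, the acetal and the α-stereocentre intact.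

**Union and endgame**

Step 16
Reactants: 15 tert-butyl{[(3S,5Z)-6-iodohept-5-en-1-yn-3-yl]oxy}dimethylsilane; 27 methyl (2R,3S)-3-formyl-5,5-dimethoxy-2-methylpentanoate
Product: 29 methyl (2R,3S)-3-[(2E,4S,6Z)-4-[(tert-butyldimethylsilyl)oxy]-1-hydroxy-7-iodo-3-methylocta-2,6-dien-1-yl]-5,5-dimethoxy-2-methylpentanoate (both C6 epimers), via E-alkenyl dimethylalane 28 (not isolated)
Conditions: Me3Al, Cp2ZrCl2 (cat.), CH2Cl2, 0 °C to rt; volatiles removed; then 27, CH2Cl2–hexane, −78 to −30 °C; cold Rochelle-salt work-up, used crude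
Reagents that add atoms: trimethylaluminium, C[Al](C)C
Why: Negishi Zr-catalysed syn-carboalumination puts CH3 on C4 and Al on C5 (fixing 4E) and the alkenylalane adds 1,2 to the aldehyde; the C6 epimer ratio is irrelevant because C6 is oxidised next (the adduct is oxidised at once, before the γ-hydroxy ester can lactonise).

Step 17
Reactants: 29 methyl (2R,3S)-3-[(2E,4S,6Z)-4-[(tert-butyldimethylsilyl)oxy]-1-hydroxy-7-iodo-3-methylocta-2,6-dien-1-yl]-5,5-dimethoxy-2-methylpentanoate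
Product: 30 methyl (2R,3S)-3-[(2E,4S,6Z)-4-[(tert-butyldimethylsilyl)oxy]-7-iodo-3-methylocta-2,6-dienoyl]-5,5-dimethoxy-2-methylpentanoate
Conditions: Dess–Martin periodinane, pyridine, CH2Cl2, 0 °C
Reagents that add atoms: none
Why: Buffered Dess–Martin oxidation converges both epimers on the β,β-disubstituted enone without epimerising C7 or cleaving the acetal.

Step 18
Reactants: 30 methyl (2R,3S)-3-[(2E,4S,6Z)-4-[(tert-butyldimethylsilyl)oxy]-7-iodo-3-methylocta-2,6-dienoyl]-5,5-dimethoxy-2-methylpentanoate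
Product: 32 (3R,4S,5S)-5-[(1E,3S,5Z)-3-[(tert-butyldimethylsilyl)oxy]-6-iodo-2-methylhepta-1,5-dien-1-yl]-4-(2,2-dimethoxyethyl)-3-methyloxolan-2-one, via 6S-hydroxy ester 31 (not isolated)
Conditions: L-Selectride, THF, −78 °C; AcOH quench; then PPTS (cat.), CH2Cl2, rt
Reagents that add atoms: none
Why: Felkin–Anh 1,2-reduction by the bulky hydride (attack anti to the CH(CH3)CO2Me branch on C7) sets C6 as S, and mild acid lactonisation onto the γ-ester gives the 6,7-trans lactone with the kinetic 11R methyl untouched.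

Step 19
Reactants: 32 (3R,4S,5S)-5-[(1E,3S,5Z)-3-[(tert-butyldimethylsilyl)oxy]-6-iodo-2-methylhepta-1,5-dien-1-yl]-4-(2,2-dimethoxyethyl)-3-methyloxolan-2-one
Product: 33 2-[(2S,3S,4R)-2-[(1E,3S,5Z)-3-hydroxy-6-iodo-2-methylhepta-1,5-dien-1-yl]-4-methyl-5-oxooxolan-3-yl]acetaldehyde
Conditions: 48% aq. HF, MeCN, 0 °C to rt
Reagents that add atoms: water, O
Why: Aqueous HF removes the TBS ether and hydrolyses the dimethyl acetal in one operation, without base that could epimerise C11.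

Step 20
Reactants: 33 2-[(2S,3S,4R)-2-[(1E,3S,5Z)-3-hydroxy-6-iodo-2-methylhepta-1,5-dien-1-yl]-4-methyl-5-oxooxolan-3-yl]acetaldehyde; 34 (2R)-2-methylbutanoic acid
Product: 35 (1E,3S,5Z)-6-iodo-2-methyl-1-[(2S,3S,4R)-4-methyl-5-oxo-3-(2-oxoethyl)oxolan-2-yl]hepta-1,5-dien-3-yl (2R)-2-methylbutanoate
Conditions: EDC·HCl, DMAP (0.2 equiv), CH2Cl2, 0 °C to rt
Reagents that add atoms: none
Why: Steglich esterification of the only free hydroxyl (C3) with catalytic DMAP at low temperature keeps the acid's α-centre intact.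

Step 21
Reactants: 35 (1E,3S,5Z)-6-iodo-2-methyl-1-[(2S,3S,4R)-4-methyl-5-oxo-3-(2-oxoethyl)oxolan-2-yl]hepta-1,5-dien-3-yl (2R)-2-methylbutanoate
Product: 36 (3R,3aS,6Z,9S,10E,11aS)-5-hydroxy-3,6,10-trimethyl-2-oxo-2,3,3a,4,5,8,9,11a-octahydrocyclodeca[b]furan-9-yl (2R)-2-methylbutanoate (both C9 epimers, germacranolide numbering)
Conditions: CrCl2 (10 equiv), NiCl2 (cat.), DMSO–THF, 2 mM (slow addition), rt
Reagents that add atoms: none
Why: Intramolecular Nozaki–Hiyama–Kishi reaction; the alkenylchromium formed with retention of the Z geometry adds chemoselectively to the aldehyde to close the ten-membered ring, and the C9 configuration is left open because it is reset in steps 22–23.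

Step 22
Reactants: 36 (3R,3aS,6Z,9S,10E,11aS)-5-hydroxy-3,6,10-trimethyl-2-oxo-2,3,3a,4,5,8,9,11a-octahydrocyclodeca[b]furan-9-yl (2R)-2-methylbutanoate (epimer mixture)
Product: 37 (3R,3aS,6Z,9S,10E,11aS)-3,6,10-trimethyl-2,5-dioxo-2,3,3a,4,5,8,9,11a-octahydrocyclodeca[b]furan-9-yl (2R)-2-methylbutanoate
Conditions: Dess–Martin periodinane, pyridine, CH2Cl2, 0 °C
Reagents that add atoms: none
Why: Dess–Martin oxidation of the allylic alcohol converges both epimers on one Z-enone under non-epimerising conditions.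

Step 23
Reactants: 37 (3R,3aS,6Z,9S,10E,11aS)-3,6,10-trimethyl-2,5-dioxo-2,3,3a,4,5,8,9,11a-octahydrocyclodeca[b]furan-9-yl (2R)-2-methylbutanoate
Product: 38 (3R,3aS,5S,6Z,9S,10E,11aS)-5-hydroxy-3,6,10-trimethyl-2-oxo-2,3,3a,4,5,8,9,11a-octahydrocyclodeca[b]furan-9-yl (2R)-2-methylbutanoate (target)
Conditions: (R)-2-methyl-CBS-oxazaborolidine (0.5 equiv), catecholborane, toluene, −78 °C
Reagents that add atoms: none
Why: Corey–Bakshi–Shibata 1,2-reduction; with the α-methyl alkenyl group as the large substituent and C8H2 as the small one, the (R)-catalyst delivers hydride to give the 9S carbinol, and the lactone and ester are inert at −78 °C.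

**Compound list**

1 | but-2-yn-1-ol | CC#CCO | starting material
2 | sodium 2,2-bis(2-methoxyethoxy)-3-methyl-2,5-dihydro-1,2-oxaaluminol-2-uide (cyclic Z-alkenylalanate) | [Na+].CC1=CCO[Al-]1(OCCOC)OCCOC | intermediate
3 | (2Z)-3-iodobut-2-en-1-ol | C/C(I)=C/CO | intermediate
4 | (2Z)-1-bromo-3-iodobut-2-ene | C/C(I)=C/CBr | intermediate
5 | glycolic acid | OCC(=O)O | starting material
6 | tert-butyldimethylsilyl [(tert-butyldimethylsilyl)oxy]acetate | CC(C)(C)[Si](C)(C)OCC(=O)O[Si](C)(C)C(C)(C)C | intermediate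
7 | [(tert-butyldimethylsilyl)oxy]acetic acid | CC(C)(C)[Si](C)(C)OCC(=O)O | intermediate
8 | (4R)-4-benzyl-1,3-oxazolidin-2-one | O=C1N[C@H](Cc2ccccc2)CO1 | starting material
9 | [(tert-butyldimethylsilyl)oxy]acetic pivalic anhydride | CC(C)(C)[Si](C)(C)OCC(=O)OC(=O)C(C)(C)C | intermediate
10 | (4R)-4-benzyl-3-{[(tert-butyldimethylsilyl)oxy]acetyl}-1,3-oxazolidin-2-one | CC(C)(C)[Si](C)(C)OCC(=O)N1[C@H](Cc2ccccc2)COC1=O | intermediate
11 | sodium (Z)-enolate of 10 | [Na+].[O-]/C(=C\O[Si](C)(C)C(C)(C)C)N1[C@H](Cc2ccccc2)COC1=O | intermediate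
12 | (4R)-4-benzyl-3-[(2S,4Z)-2-[(tert-butyldimethylsilyl)oxy]-5-iodohex-4-enoyl]-1,3-oxazolidin-2-one | C/C(I)=C/C[C@H](O[Si](C)(C)C(C)(C)C)C(=O)N1[C@H](Cc2ccccc2)COC1=O | intermediate
13 | (2S,4Z)-2-[(tert-butyldimethylsilyl)oxy]-5-iodohex-4-en-1-ol | C/C(I)=C/C[C@H](O[Si](C)(C)C(C)(C)C)CO | intermediate
14 | (2S,4Z)-2-[(tert-butyldimethylsilyl)oxy]-5-iodohex-4-enal | C/C(I)=C/C[C@H](O[Si](C)(C)C(C)(C)C)C=O | intermediate
15 | tert-butyl{[(3S,5Z)-6-iodohept-5-en-1-yn-3-yl]oxy}dimethylsilane | C/C(I)=C/C[C@H](O[Si](C)(C)C(C)(C)C)C#C | intermediate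
16 | pent-4-enoyl chloride | C=CCCC(=O)Cl | starting material
17 | lithium (4R)-4-benzyl-2-oxo-1,3-oxazolidin-3-ide | [Li+].O=C1[N-][C@H](Cc2ccccc2)CO1 | intermediate
18 | (4R)-4-benzyl-3-(pent-4-enoyl)-1,3-oxazolidin-2-one | C=CCCC(=O)N1[C@H](Cc2ccccc2)COC1=O | intermediate
19 | methyl (2R)-2-hydroxypropanoate (methyl D-lactate) | C[C@@H](O)C(=O)OC | starting material
20 | methyl (2R)-2-{[(trifluoromethyl)sulfonyl]oxy}propanoate | C[C@@H](OS(=O)(=O)C(F)(F)F)C(=O)OC | intermediate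
21 | lithium (Z)-enolate of 18 | [Li+].[O-]/C(=C\CC=C)N1[C@H](Cc2ccccc2)COC1=O | intermediate
22 | methyl (2R,3S)-3-{[(4R)-4-benzyl-2-oxo-1,3-oxazolidin-3-yl]carbonyl}-2-methylhex-5-enoate | COC(=O)[C@H](C)[C@H](CC=C)C(=O)N1[C@H](Cc2ccccc2)COC1=O | intermediate
23 | secondary ozonide (1,2,4-trioxolane) of 22 | COC(=O)[C@H](C)[C@H](CC1OCOO1)C(=O)N1[C@H](Cc2ccccc2)COC1=O | intermediate
24 | methyl (2R,3S)-3-{[(4R)-4-benzyl-2-oxo-1,3-oxazolidin-3-yl]carbonyl}-2-methyl-5-oxopentanoate | COC(=O)[C@H](C)[C@H](CC=O)C(=O)N1[C@H](Cc2ccccc2)COC1=O | intermediate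
25 | methyl (2R,3S)-3-{[(4R)-4-benzyl-2-oxo-1,3-oxazolidin-3-yl]carbonyl}-5,5-dimethoxy-2-methylpentanoate | COC(=O)[C@H](C)[C@H](CC(OC)OC)C(=O)N1[C@H](Cc2ccccc2)COC1=O | intermediate
26 | methyl (2R,3S)-3-[(ethylsulfanyl)carbonyl]-5,5-dimethoxy-2-methylpentanoate | COC(=O)[C@H](C)[C@H](CC(OC)OC)C(=O)SCC | intermediate
27 | methyl (2R,3S)-3-formyl-5,5-dimethoxy-2-methylpentanoate | COC(=O)[C@H](C)[C@H](CC(OC)OC)C=O | intermediate
28 | {(1E,3S,5Z)-3-[(tert-butyldimethylsilyl)oxy]-6-iodo-2-methylhepta-1,5-dien-1-yl}dimethylalane | C/C(I)=C/C[C@H](O[Si](C)(C)C(C)(C)C)/C(C)=C/[Al](C)C | intermediate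
29 | methyl (2R,3S)-3-[(2E,4S,6Z)-4-[(tert-butyldimethylsilyl)oxy]-1-hydroxy-7-iodo-3-methylocta-2,6-dien-1-yl]-5,5-dimethoxy-2-methylpentanoate (both carbinol epimers) | COC(=O)[C@H](C)[C@H](CC(OC)OC)C(O)/C=C(C)/[C@@H](O[Si](C)(C)C(C)(C)C)C/C=C(/C)I | intermediate
30 | methyl (2R,3S)-3-[(2E,4S,6Z)-4-[(tert-butyldimethylsilyl)oxy]-7-iodo-3-methylocta-2,6-dienoyl]-5,5-dimethoxy-2-methylpentanoate | COC(=O)[C@H](C)[C@H](CC(OC)OC)C(=O)/C=C(C)/[C@@H](O[Si](C)(C)C(C)(C)C)C/C=C(/C)I | intermediate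
31 | methyl (2R,3S)-3-[(1S,2E,4S,6Z)-4-[(tert-butyldimethylsilyl)oxy]-1-hydroxy-7-iodo-3-methylocta-2,6-dien-1-yl]-5,5-dimethoxy-2-methylpentanoate | COC(=O)[C@H](C)[C@H](CC(OC)OC)[C@H](O)/C=C(C)/[C@@H](O[Si](C)(C)C(C)(C)C)C/C=C(/C)I | intermediate
32 | (3R,4S,5S)-5-[(1E,3S,5Z)-3-[(tert-butyldimethylsilyl)oxy]-6-iodo-2-methylhepta-1,5-dien-1-yl]-4-(2,2-dimethoxyethyl)-3-methyloxolan-2-one | COC(OC)C[C@@H]1[C@@H](/C=C(C)/[C@@H](O[Si](C)(C)C(C)(C)C)C/C=C(/C)I)OC(=O)[C@@H]1C | intermediate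
33 | 2-[(2S,3S,4R)-2-[(1E,3S,5Z)-3-hydroxy-6-iodo-2-methylhepta-1,5-dien-1-yl]-4-methyl-5-oxooxolan-3-yl]acetaldehyde | O=CC[C@@H]1[C@@H](/C=C(C)/[C@@H](O)C/C=C(/C)I)OC(=O)[C@@H]1C | intermediate
34 | (2R)-2-methylbutanoic acid | CC[C@@H](C)C(=O)O | starting material
35 | (1E,3S,5Z)-6-iodo-2-methyl-1-[(2S,3S,4R)-4-methyl-5-oxo-3-(2-oxoethyl)oxolan-2-yl]hepta-1,5-dien-3-yl (2R)-2-methylbutanoate | O=CC[C@@H]1[C@@H](/C=C(C)/[C@@H](OC(=O)[C@H](C)CC)C/C=C(/C)I)OC(=O)[C@@H]1C | intermediate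
36 | (3R,3aS,6Z,9S,10E,11aS)-5-hydroxy-3,6,10-trimethyl-2-oxo-2,3,3a,4,5,8,9,11a-octahydrocyclodeca[b]furan-9-yl (2R)-2-methylbutanoate (both C5 epimers; C5 = germacrane C9) | CC[C@@H](C)C(=O)O[C@H]1C/C=C(/C)C(O)C[C@@H]2[C@@H](/C=C/1C)OC(=O)[C@@H]2C | intermediate
37 | (3R,3aS,6Z,9S,10E,11aS)-3,6,10-trimethyl-2,5-dioxo-2,3,3a,4,5,8,9,11a-octahydrocyclodeca[b]furan-9-yl (2R)-2-methylbutanoate | CC[C@@H](C)C(=O)O[C@H]1C/C=C(/C)C(=O)C[C@@H]2[C@@H](/C=C/1C)OC(=O)[C@@H]2C | intermediate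
38 | (3R,3aS,5S,6Z,9S,10E,11aS)-5-hydroxy-3,6,10-trimethyl-2-oxo-2,3,3a,4,5,8,9,11a-octahydrocyclodeca[b]furan-9-yl (2R)-2-methylbutanoate (CNP0276536.1) | CC[C@@H](C)C(=O)O[C@H]1C/C=C(/C)[C@@H](O)C[C@@H]2[C@@H](/C=C/1C)OC(=O)[C@@H]2C | target

**Step count and risks**

Total step count: 23.
Longest linear sequence: 14 steps (3, 4, 5, 6, 7, 8, 16–23). The branch from 1 (steps 1, 2, 5–8, 16–23) and the East branch (steps 9, 11–15, 16–23) are equally long. 14/23 = 0.61.

The three steps most likely to fail: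

Step 16 (carboalumination of a propargylic silyl ether bearing a vinyl iodide, then alane addition to an enolisable aldehyde). Fallback: it sets out from 15. The same carboalumination is run, but alane 28 is quenched with iodine to give tert-butyl{[(1E,3S,5Z)-1,6-diiodo-2-methylhepta-1,5-dien-3-yl]oxy}dimethylsilane F1. F1 is then joined to 27 by an intermolecular Nozaki–Hiyama–Kishi coupling (CrCl2, about 0.1 mol% NiCl2, DMSO, rt). The unhindered E-CH=I terminus should react well ahead of the α-methyl Z-iodide, but this selectivity is unproven and must be checked. The route is rejoined at 29.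

Step 21 (ten-membered ring closure; risk of oligomers or no cyclisation of the lactone-constrained chain). Fallback: it sets out from 35. Pinnick oxidation (NaClO2, NaH2PO4, 2-methylbut-2-ene) gives the carboxylic acid F2. Mukaiyama thioesterification (2,2'-dipyridyl disulfide, PPh3) gives the S-pyridin-2-yl thioester F3. A Kishi-type Fe/Cu-mediated reductive alkenyl iodide–thioester ketone coupling (Mn as reductant, high dilution) then closes the ring directly as the enone. The route is rejoined at 37, so step 22 is skipped.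

Step 23 (reagent control at C9 may be overridden by the macrocycle's conformation). Fallback: it sets out from 36. The two NHK epimers are separated; the 9S epimer is 38 itself. The 9R epimer F4 is inverted by a Mitsunobu reaction with chloroacetic acid (PPh3, DIAD, toluene, 0 °C) to the 9S chloroacetate F5. F5 is cleaved selectively with thiourea and NaHCO3 in EtOH, which leaves the lactone and the 2-methylbutanoate alone. The route is rejoined at 38.

**Further compounds**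

F1 | step 16 | tert-butyl{[(1E,3S,5Z)-1,6-diiodo-2-methylhepta-1,5-dien-3-yl]oxy}dimethylsilane | C/C(I)=C/C[C@H](O[Si](C)(C)C(C)(C)C)/C(C)=C/I
F2 | step 21 | 2-[(2S,3S,4R)-2-[(1E,3S,5Z)-6-iodo-2-methyl-3-{[(2R)-2-methylbutanoyl]oxy}hepta-1,5-dien-1-yl]-4-methyl-5-oxooxolan-3-yl]acetic acid | OC(=O)C[C@@H]1[C@@H](/C=C(C)/[C@@H](OC(=O)[C@H](C)CC)C/C=C(/C)I)OC(=O)[C@@H]1C
F3 | step 21 | S-pyridin-2-yl 2-[(2S,3S,4R)-2-[(1E,3S,5Z)-6-iodo-2-methyl-3-{[(2R)-2-methylbutanoyl]oxy}hepta-1,5-dien-1-yl]-4-methyl-5-oxooxolan-3-yl]ethanethioate | O=C(C[C@@H]1[C@@H](/C=C(C)/[C@@H](OC(=O)[C@H](C)CC)C/C=C(/C)I)OC(=O)[C@@H]1C)Sc1ccccn1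
F4 | step 23 | (3R,3aS,5R,6Z,9S,10E,11aS)-5-hydroxy-3,6,10-trimethyl-2-oxo-2,3,3a,4,5,8,9,11a-octahydrocyclodeca[b]furan-9-yl (2R)-2-methylbutanoate (9-epi-38) | CC[C@@H](C)C(=O)O[C@H]1C/C=C(/C)[C@H](O)C[C@@H]2[C@@H](/C=C/1C)OC(=O)[C@@H]2C
F5 | step 23 | (3R,3aS,5S,6Z,9S,10E,11aS)-5-[(chloroacetyl)oxy]-3,6,10-trimethyl-2-oxo-2,3,3a,4,5,8,9,11a-octahydrocyclodeca[b]furan-9-yl (2R)-2-methylbutanoate | CC[C@@H](C)C(=O)O[C@H]1C/C=C(/C)[C@@H](OC(=O)CCl)C[C@@H]2[C@@H](/C=C/1C)OC(=O)[C@@H]2C
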